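Ring A carries oxygen at C1, C2 and C4, the 1,2,4-benzenetriol pattern that lies latent in the six carbons of a 5-(oxymethyl)furfural. The C2–O–aryl link is therefore made first, at an sp3 carbon, by alkylating 2,4-dibromophenol. The precursor is the furfural 3 with an ArOCH2 group at furan C5. In one redox-neutral operation hot water opens the furan to a 2,5-dioxohexanal, the ArOCH2 carbon (future C2) condenses with the formyl carbon (future C3), and aromatisation gives hydroquinone 6 with the ether already in place. Phenol differentiation, dibromination at C3 and C5 directed by the free C4 hydroxyl, O-methylation and ester removal complete the target.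

Key step: step 2

Remark on numbering:
- Ring A is C1 (OH), C2 (OAr), C3 (Br), C4 (OMe), C5 (Br), C6 (H).
- Ring B is the 2,4-dibromophenyl ring (Ar, primed locants).
- Atom map for the key step: furan C5 → C1, exocyclic CH2 → C2, formyl C → C3, furan C2 → C4, furan C3 → C5, furan C4 → C6.
- The target is achiral, so no stereodescriptor is needed.

Step 1
Reactants: 1 5-(chloromethyl)furan-2-carbaldehyde; 2 2,4-dibromophenol
Product: 3 5-[(2,4-dibromophenoxy)methyl]furan-2-carbaldehyde
Conditions: K2CO3 (1.5 equiv), MeCN, rt → 50 °C
Reagents that add atoms: none
Why: Williamson ether synthesis, in which the phenoxide of 2 displaces chloride from the activated furfuryl carbon of 1 by SN2 under mild carbonate conditions that leave the non-enolisable aldehyde and the aryl bromides untouched.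

Step 2
Reactants: 3 5-[(2,4-dibromophenoxy)methyl]furan-2-carbaldehyde
Product: 6 2-(2,4-dibromophenoxy)benzene-1,4-diol, via dioxohexanal 4 (not isolated), via cyclohexenedione 5 (not isolated)
Conditions: ZnCl2 (20 mol %), degassed H2O–1,4-dioxane (1:1, 0.02 M), pressurised flow coil, 250–280 °C, residence time of minutes, rapid cooling, work-up under Ar
Reagents that add atoms: water, SMILES O
Why: Proposed new method: ZnCl2 binds the formyl oxygen of 3, water adds to furan C5 in a vinylogous sense, and the resulting hemiketal opens and tautomerises to the tricarbonyl compound 4, a net hydration. The ketone flanking the ArOCH2 group enolises toward that inductively acidified carbon, which attacks the aldehyde in a 6-(enolendo)-exo-trig aldol closure that makes the C2–C3 bond and ring A; loss of water gives 5, and two keto–enol shifts turn 5 irreversibly into hydroquinone 6, so that 3 and 6 are isomers. The closest known reaction type is the hydrothermal, ZnCl2-assisted rearrangement of 5-(hydroxymethyl)furfural to 1,2,4-benzenetriol by way of 6-hydroxy-2,5-dioxohexanal, which has not been extended to an aryloxymethyl substrate. No stereocentre remains in 6, so none has to be controlled. Ring-size selectivity is needed and should be secured because aldol additions are reversible, the aldehyde is the best electrophile, the rival attack on the neighbouring ketone is a 5-(enolendo)-exo-trig process, and only the six-membered adduct can drain into an arene. Chemoselectivity for hydration over ionisation of the furfuryl C–O bond is also needed and is served by the electron-poor formylfuran, by the weakly basic aryl ether oxygen and by a near-neutral Lewis-acidic medium at high dilution without air, in which the aryl bromides and the diaryl ether of 6 should persist.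

Step 3
Reactants: 6 2-(2,4-dibromophenoxy)benzene-1,4-diol
Product: 7 2-(2,4-dibromophenoxy)benzene-1,4-diyl diacetate
Conditions: Ac2O (3 equiv), pyridine, 0 °C → rt, Ar
Reagents that add atoms: acetic anhydride, SMILES CC(=O)OC(C)=O
Why: Pyridine-promoted O-acylation of both phenols, which also turns the air-sensitive hydroquinone into a stable diester that is easy to purify.

Step 4
Reactants: 7 2-(2,4-dibromophenoxy)benzene-1,4-diyl diacetate
Product: 8 2-(2,4-dibromophenoxy)-4-hydroxyphenyl acetate
Conditions: pyrrolidine (1.0 equiv), MeCN, −10 → 0 °C
Reagents that add atoms: none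
Why: Aminolysis of an aryl ester with the amine as limiting reagent, in which the C4 acetate has two ortho hydrogens and a leaving phenoxide that feels the C2 aryloxy group only as a meta inductive acceptor, whereas the C1 acetate is screened by that ortho aryloxy group, so cleavage should occur at C4 and stop after one ester (recovered 6 or isomeric monoacetate can be re-acetylated to 7).

Step 5
Reactants: 8 2-(2,4-dibromophenoxy)-4-hydroxyphenyl acetate
Product: 9 3,5-dibromo-2-(2,4-dibromophenoxy)-4-hydroxyphenyl acetate
Conditions: Br2 (2.05 equiv), AcOH–CH2Cl2, 0 °C → rt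
Reagents that add atoms: bromine, SMILES BrBr
Why: Electrophilic aromatic bromination governed by the free C4 hydroxyl, whose para position is blocked, so both ortho sites C3 and C5 (also ortho and para to the C2 ether oxygen) should react, while C6 lies meta to both donors next to the weakly donating acetoxy group and ring B is deactivated by its two bromines.

Step 6
Reactants: 9 3,5-dibromo-2-(2,4-dibromophenoxy)-4-hydroxyphenyl acetate
Product: 10 3,5-dibromo-2-(2,4-dibromophenoxy)-4-methoxyphenyl acetate
Conditions: MeI (1.5 equiv), K2CO3 (1.2 equiv), dry acetone, rt → 40 °C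
Reagents that add atoms: iodomethane, SMILES CI
Why: Williamson O-methylation, in which the acidic 2,6-dibromophenol unit is ionised by K2CO3, the small electrophile tolerates the two flanking bromines, and the weakly nucleophilic phenoxide in a dry aprotic medium should leave the C1 acetate alone.

Step 7
Reactants: 10 3,5-dibromo-2-(2,4-dibromophenoxy)-4-methoxyphenyl acetate
Product: 11 3,5-dibromo-2-(2,4-dibromophenoxy)-4-methoxyphenol (target)
Conditions: NH3 (7 M in MeOH), 0 °C → rt
Reagents that add atoms: none
Why: Ammonolysis of the aryl acetate should free the C1 phenol under conditions too mild to affect the aryl bromides, the methyl ether or the diaryl ether.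

Compound list
1 | 5-(chloromethyl)furan-2-carbaldehyde | O=Cc1ccc(CCl)o1 | starting material
2 | 2,4-dibromophenol | Oc1ccc(Br)cc1Br | starting material
3 | 5-[(2,4-dibromophenoxy)methyl]furan-2-carbaldehyde | O=Cc1ccc(COc2ccc(Br)cc2Br)o1 | intermediate
4 | 6-(2,4-dibromophenoxy)-2,5-dioxohexanal (not isolated) | O=CC(=O)CCC(=O)COc1ccc(Br)cc1Br | intermediate
5 | 2-(2,4-dibromophenoxy)cyclohex-2-ene-1,4-dione (not isolated) | O=C1CCC(=O)C(Oc2ccc(Br)cc2Br)=C1 | intermediate
6 | 2-(2,4-dibromophenoxy)benzene-1,4-diol | Oc1ccc(O)c(Oc2ccc(Br)cc2Br)c1 | intermediate
7 | 2-(2,4-dibromophenoxy)benzene-1,4-diyl diacetate | CC(=O)Oc1ccc(OC(C)=O)c(Oc2ccc(Br)cc2Br)c1 | intermediate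
8 | 2-(2,4-dibromophenoxy)-4-hydroxyphenyl acetate | CC(=O)Oc1ccc(O)cc1Oc1ccc(Br)cc1Br | intermediate
9 | 3,5-dibromo-2-(2,4-dibromophenoxy)-4-hydroxyphenyl acetate | CC(=O)Oc1cc(Br)c(O)c(Br)c1Oc1ccc(Br)cc1Br | intermediate
10 | 3,5-dibromo-2-(2,4-dibromophenoxy)-4-methoxyphenyl acetate | CC(=O)Oc1cc(Br)c(OC)c(Br)c1Oc1ccc(Br)cc1Br | intermediate
11 | 3,5-dibromo-2-(2,4-dibromophenoxy)-4-methoxyphenol | COc1c(Br)cc(O)c(Oc2ccc(Br)cc2Br)c1Br | target

Total step count: 7. Longest linear sequence: 7 steps (from 1 or 2 to 11).

Steps most likely to fail

1. Step 2 (new method).
What may go wrong: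
- Solvolysis of the furfuryl C–O bond may run ahead of furan opening, with loss of the phenol and entry into the levulinic acid channel.
- The ring may close to five members.
- The tricarbonyl intermediate may polymerise.
- The product may oxidise in air.

Masking the aldehyde as an acetal is not advised, because a more electron-rich furan would ionise faster at the furfuryl position.

Fallback, known chemistry only: it sets out from 2. A Chan–Lam coupling is run with (2,5-dimethoxyphenyl)boronic acid (COc1ccc(OC)c(B(O)O)c1), Cu(OAc)2, pyridine, 4 Å molecular sieves, CH2Cl2, air, rt. These conditions spare aryl bromides and should give 2-(2,4-dibromophenoxy)-1,4-dimethoxybenzene F1. Double ether cleavage with BBr3 (CH2Cl2, −78 °C → rt) then returns to the route at 6.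

2. Step 4.
What may go wrong: poor discrimination between the two acetates, or cleavage of both.

Fallback: the differentiation is built by kinetic protection instead of partial deprotection, setting out from 6.
- TBSCl (1.0 equiv), imidazole, DMF, 0 °C should silylate only the exposed C4 hydroxyl and give 4-[(tert-butyldimethylsilyl)oxy]-2-(2,4-dibromophenoxy)phenol F2.
- Ac2O in pyridine should then give 4-[(tert-butyldimethylsilyl)oxy]-2-(2,4-dibromophenoxy)phenyl acetate F3.
- KHF2 in MeOH at rt removes a phenolic silyl ether without touching an aryl acetate and returns to the route at 8.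

3. Step 6.
What may go wrong:
- Base-induced transfer or loss of the acetyl group, followed by methylation at the C1 oxygen.
- Sluggish alkylation of the crowded phenoxide.

Fallback: the ester is taken out of play and acidity is used as the control element, setting out from 9. NH3 in MeOH should give 3,5-dibromo-2-(2,4-dibromophenoxy)benzene-1,4-diol F4. One equivalent of TMSCHN2 (toluene–MeOH, 0 °C) then methylates through a proton-transfer-gated pathway. The markedly more acidic C4 hydroxyl between the two bromines should react first, which returns to the route at 11.

Further compounds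
F1 | step 2 | 2-(2,4-dibromophenoxy)-1,4-dimethoxybenzene | COc1ccc(OC)c(Oc2ccc(Br)cc2Br)c1
F2 | step 4 | 4-[(tert-butyldimethylsilyl)oxy]-2-(2,4-dibromophenoxy)phenol | CC(C)(C)[Si](C)(C)Oc1ccc(O)c(Oc2ccc(Br)cc2Br)c1
F3 | step 4 | 4-[(tert-butyldimethylsilyl)oxy]-2-(2,4-dibromophenoxy)phenyl acetate | CC(=O)Oc1ccc(O[Si](C)(C)C(C)(C)C)cc1Oc1ccc(Br)cc1Br
F4 | step 6 | 3,5-dibromo-2-(2,4-dibromophenoxy)benzene-1,4-diol | Oc1cc(Br)c(O)c(Br)c1Oc1ccc(Br)cc1Br
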